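Retrosynthetic cuts, in order: the bridge CH2–C4 bond to the dienone ring, the bridge CH2–C6 bond of the chromene, the exocyclic acyl–C2 bond of the dienone ring, removal of the two-carbon unit C2–C3 from that ring (which shrinks it to a cyclobutenone), the pyran bonds O1–C2 and C4–C4a, and the aryl–acyl bond.
Enabling feature: in the drawn tautomer the carbocycle is a 6,6-dimethylcyclohexa-2,4-dien-1-one. Its sp3 carbon C6(CH3)2 is bonded to C1=O, and oxygen sits on C1, C3 and C5. A dienylketene forms exactly the C1–C6 bond by 6π closure, the oxygen pattern is that of one ketene plus two ynol ethers, and the quaternary C6 forbids aromatisation.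
Forward, half A: dimethylketene plus ethoxyacetylene gives the four-membered ring. A second ethoxyacetylene expands it from four to six atoms, and hydrolysis and C-acylation follow.
Forward, half B: phloroglucinol is acylated and the para OH is silylated. The pyran ring is built onto the ortho OH (aldol-type step, then oxa-6π), followed by desilylation and aminomethylation at C6.
Union: the Mannich base gives an o-quinone methide, which the enol of half A traps, so the CH2 bridge is made last.
Stereochemistry: there is none to set, because the target has no stereocentre and its only non-enolic C=C is held cis in the pyran ring.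

Key step: step 2

Remark: the target is achiral (no stereocentre, no configurationally free double bond), so no enantiocontrol is needed. Enol forms are drawn throughout in the tautomer of the given SMILES.

Step 1
Reactants: 1 isobutyryl chloride; 2 ethoxyacetylene
Product: 4 3-ethoxy-4,4-dimethylcyclobut-2-en-1-one, via dimethylketene 3 (not isolated)
Conditions: Et3N, Et2O, 0 °C to reflux
Reagents that add atoms: none
Why: Dehydrochlorination gives dimethylketene 3, which undergoes the classical ketene/ynol ether [2+2] cycloaddition, the nucleophilic CH terminus of 2 bonding to the ketene carbonyl carbon so that OEt ends up at C3 next to the C(CH3)2 carbon.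

Step 2
Reactants: 4 3-ethoxy-4,4-dimethylcyclobut-2-en-1-one; 2 ethoxyacetylene
Product: 8 3,5-diethoxy-6,6-dimethylcyclohexa-2,4-dien-1-one, via vinylketene 5 (not isolated), via alkenylcyclobutenone 6 (not isolated), via dienylketene 7 (not isolated)
Conditions: 2 (5 equiv), hν (254 nm, quartz), hexanes, 20 °C; evaporate excess 2; toluene, 90 °C, dark
Reagents that add atoms: none
Why: Light opens 4 by 4π electrocyclic cleavage of its C1–C4 bond to vinylketene 5, the ketene C=C of 5 adds ynol ether 2 to give 6, heat opens 6 (conrotatory 4π) to dienylketene 7, and 7 closes to 8; in sum the two alkyne carbons are inserted between C1 and C2 of 4, a 4→6 ring expansion in which all four ring atoms of 4 are kept. This is the Danheiser annulation of a cyclobutenone and an alkoxyalkyne, and the closure onto a fully substituted terminus is the thermal reverse of the Barton–Quinkert photo-opening of 6,6-disubstituted cyclohexa-2,4-dienones and the last event of the Wulff cyclohexadienone annulation. Modes of closure: the four-membered ring of 6 by [2+2] cycloaddition, the six-membered ring of 8 by disrotatory 6π electrocyclization between the ketene carbon (C1) and the C(CH3)2 terminus (C6). The quaternary C6 blocks the enolisation that normally ends the sequence in a phenol, so the dearomatised ring of the target is kept. The step needs regioselectivity in the [2+2] event, and polarity secures it: the nucleophilic CH terminus of 2 bonds to the electrophilic ketene carbon, which places the new OEt at C3 and completes the 1,3,5-oxygen pattern; the ring openings are reversible, so 5 that does not meet 2 returns to 4, and only the rotamer of 7 that has the alkenyl arm turned inward is drained to 8. No stereocentre is left, since C4 of 6 is formed racemic and becomes sp2 again; light is used for the first opening because 2 loses ethylene (retro-ene) at the temperature that a 4,4-dimethyl-3-alkoxycyclobutenone would need.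

Step 3
Reactants: 8 3,5-diethoxy-6,6-dimethylcyclohexa-2,4-dien-1-one
Product: 9 filicinic acid (3,5-dihydroxy-6,6-dimethylcyclohexa-2,4-dien-1-one)
Conditions: 2 M aq HCl, THF, reflux
Reagents that add atoms: water, O
Why: Both OEt groups are vinylogous ester oxygens, so acid-catalysed addition of water and loss of ethanol (vinylogous ester hydrolysis) should give the symmetric enolised triketone, which holds no acid-labile group.

Step 4
Reactants: 9 filicinic acid; 1 isobutyryl chloride
Product: 10 isobutyrylfilicinic acid (3,5-dihydroxy-6,6-dimethyl-2-(2-methylpropanoyl)cyclohexa-2,4-dien-1-one)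
Conditions: AlCl3 (3 equiv), CH2Cl2–PhNO2, 0 to 40 °C; 1 M HCl work-up
Reagents that add atoms: none
Why: Friedel–Crafts-type C-acylation of an enolised β-triketone that behaves like a phenol; the two nucleophilic CH carbons are equivalent by symmetry and the first acyl group deactivates the ring against a second one.

Step 5
Reactants: 11 phloroglucinol; 1 isobutyryl chloride
Product: 12 phlorisobutyrophenone (2-methyl-1-(2,4,6-trihydroxyphenyl)propan-1-one)
Conditions: AlCl3 (4 equiv), CH2Cl2–PhNO2, reflux; ice/HCl work-up
Reagents that add atoms: none
Why: Friedel–Crafts acylation of the very electron-rich arene should stop after one acyl group because the chelated ketone deactivates the ring.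

Step 6
Reactants: 12 phlorisobutyrophenone
Product: 13 1-[2,6-dihydroxy-4-(triisopropylsilyloxy)phenyl]-2-methylpropan-1-one
Conditions: TIPSCl (1.05 equiv), imidazole, DMF, 0 °C
Reagents that add atoms: chlorotriisopropylsilane (TIPSCl), CC(C)[Si](Cl)(C(C)C)C(C)C
Why: The two ortho OH groups are hydrogen-bonded to and shielded by the ketone, so the bulky silyl chloride should take the free and most acidic para OH (selective phenol silylation), which blocks the oxygen that would otherwise lead to the 6-acyl chromene.

Step 7
Reactants: 13 1-[2,6-dihydroxy-4-(triisopropylsilyloxy)phenyl]-2-methylpropan-1-one; 14 3-methylbut-2-enal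
Product: 16 1-[7-hydroxy-2,2-dimethyl-5-(triisopropylsilyloxy)-2H-chromen-8-yl]-2-methylpropan-1-one, via o-quinone methide 15 (not isolated)
Conditions: 14 (1.1 equiv), ethylenediammonium diacetate (20 mol %), toluene, reflux, Dean–Stark
Reagents that add atoms: none
Why: Iminium-catalysed aldol-type C-alkylation at a ring CH, loss of water to o-quinone methide 15 and oxa-6π electrocyclization (formal [3+3] chromene synthesis) can close only onto the free OH next to the acyl-bearing carbon, because the other flanking oxygen is silylated, and this fixes the 8-acyl regiochemistry.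

Step 8
Reactants: 16 1-[7-hydroxy-2,2-dimethyl-5-(triisopropylsilyloxy)-2H-chromen-8-yl]-2-methylpropan-1-one
Product: 17 1-(5,7-dihydroxy-2,2-dimethyl-2H-chromen-8-yl)-2-methylpropan-1-one
Conditions: TBAF, AcOH, THF, 0 °C
Reagents that add atoms: none
Why: Fluoride-induced cleavage of the aryl silyl ether under acetic acid buffering avoids the strong acid that could open the pyran ring and re-close it onto the freed 5-OH.

Step 9
Reactants: 17 1-(5,7-dihydroxy-2,2-dimethyl-2H-chromen-8-yl)-2-methylpropan-1-one; 18 Eschenmoser's salt
Product: 19 1-[6-(dimethylaminomethyl)-5,7-dihydroxy-2,2-dimethyl-2H-chromen-8-yl]-2-methylpropan-1-one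
Conditions: Et3N, CH2Cl2, 0 °C to rt
Reagents that add atoms: none
Why: Phenolic Mannich reaction with the preformed iminium salt at C6, the only free aromatic position and flanked by two OH groups, with no free formaldehyde present that could bridge two chromene units.

Step 10
Reactants: 19 1-[6-(dimethylaminomethyl)-5,7-dihydroxy-2,2-dimethyl-2H-chromen-8-yl]-2-methylpropan-1-one; 10 isobutyrylfilicinic acid
Product: 21 uliginosin B, via o-quinone methide 20 (not isolated)
Conditions: 1,4-dioxane, 80 °C, N2 sweep, dark
Reagents that add atoms: none
Why: The acidic enol 10 protonates the amine of 19, loss of dimethylamine gives o-quinone methide 20, and the enolate of 10 adds through its only CH carbon (Michael addition to an o-quinone methide released from a Mannich base); each partner has a single nucleophilic carbon and that of 19 is blocked, so only the cross-coupled bridge should form.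

Compound list
1 | isobutyryl chloride | CC(C)C(=O)Cl | starting material
2 | ethoxyacetylene | C#COCC | starting material
3 | dimethylketene | CC(C)=C=O | intermediate
4 | 3-ethoxy-4,4-dimethylcyclobut-2-en-1-one | CCOC1=CC(=O)C1(C)C | intermediate
5 | 3-ethoxy-4-methylpenta-1,3-dien-1-one (vinylketene) | CCOC(C=C=O)=C(C)C | intermediate
6 | 3-ethoxy-4-(1-ethoxy-2-methylprop-1-en-1-yl)cyclobut-2-en-1-one (racemic, transient) | CCOC1=CC(=O)C1C(OCC)=C(C)C | intermediate
7 | (3E)-3,5-diethoxy-6-methylhepta-1,3,5-trien-1-one (dienylketene) | O=C=C/C(OCC)=C\C(OCC)=C(C)C | intermediate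
8 | 3,5-diethoxy-6,6-dimethylcyclohexa-2,4-dien-1-one | CCOC1=CC(OCC)=CC(=O)C1(C)C | intermediate
9 | filicinic acid (3,5-dihydroxy-6,6-dimethylcyclohexa-2,4-dien-1-one) | CC1(C)C(O)=CC(O)=CC1=O | intermediate
10 | isobutyrylfilicinic acid | CC(C)C(=O)C1=C(O)C=C(O)C(C)(C)C1=O | intermediate
11 | phloroglucinol | Oc1cc(O)cc(O)c1 | starting material
12 | phlorisobutyrophenone | CC(C)C(=O)c1c(O)cc(O)cc1O | intermediate
13 | 1-[2,6-dihydroxy-4-(triisopropylsilyloxy)phenyl]-2-methylpropan-1-one | CC(C)C(=O)c1c(O)cc(O[Si](C(C)C)(C(C)C)C(C)C)cc1O | intermediate
14 | 3-methylbut-2-enal | CC(C)=CC=O | starting material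
15 | 3-hydroxy-6-(3-methylbut-2-en-1-ylidene)-2-(2-methylpropanoyl)-5-(triisopropylsilyloxy)cyclohexa-2,4-dien-1-one (side chain cis to the ring C=O) | CC(C)=C/C=C1\C(=O)C(C(=O)C(C)C)=C(O)C=C1O[Si](C(C)C)(C(C)C)C(C)C | intermediate
16 | 1-[7-hydroxy-2,2-dimethyl-5-(triisopropylsilyloxy)-2H-chromen-8-yl]-2-methylpropan-1-one | CC(C)C(=O)c1c(O)cc(O[Si](C(C)C)(C(C)C)C(C)C)c2C=CC(C)(C)Oc12 | intermediate
17 | 1-(5,7-dihydroxy-2,2-dimethyl-2H-chromen-8-yl)-2-methylpropan-1-one | CC(C)C(=O)c1c(O)cc(O)c2C=CC(C)(C)Oc12 | intermediate
18 | Eschenmoser's salt (N,N-dimethylmethyleneiminium iodide) | C[N+](C)=C.[I-] | starting material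
19 | 1-[6-(dimethylaminomethyl)-5,7-dihydroxy-2,2-dimethyl-2H-chromen-8-yl]-2-methylpropan-1-one | CC(C)C(=O)c1c(O)c(CN(C)C)c(O)c2C=CC(C)(C)Oc12 | intermediate
20 | 7-hydroxy-2,2-dimethyl-6-methylidene-8-(2-methylpropanoyl)-2H-chromen-5(6H)-one | C=C1C(=O)C2=C(OC(C)(C)C=C2)C(C(=O)C(C)C)=C1O | intermediate
21 | uliginosin B | CC(C)C(=O)C1=C(O)C(Cc2c(O)c3c(c(C(=O)C(C)C)c2O)OC(C)(C)C=C3)=C(O)C(C)(C)C1=O | target

Total step count: 10. Longest linear sequence: 6 (steps 5, 6, 7, 8, 9, 10). The other branch has 5 (steps 1, 2, 3, 4, 10).

Steps most likely to fail

Step 2. The vinylketene may be lost by a [1,5]-hydrogen shift from the methyl group that lies cis to the ketene, or by self-addition, before the alkyne reaches it. Inward rotation of the bulky alkenyl arm in the second ring opening may also be too slow to feed the 6π closure.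
Fallback: set out from 12 and treat it with MeI and NaOMe in MeOH. Alkylative dearomatisation (double C-methylation at one ring CH carbon of an acylphloroglucinol) should give 10 directly, where the route is rejoined. Steps 1–4 are then not needed, and the detour makes no compound outside the list (F0).

Step 10. The CH2 unit may be passed between the partners by retro-Mannich and retro-Michael events, which would scramble the bridge towards symmetric dimers. Thermal opening of the pyran and re-closure onto the neighbouring phenol oxygen is also possible.
Fallback: set out from 17 and carry the bridge carbon at the aldehyde level. Vilsmeier–Haack formylation (POCl3, DMF, then water) should give 5,7-dihydroxy-2,2-dimethyl-8-(2-methylpropanoyl)-2H-chromene-6-carbaldehyde F1. Proline-catalysed Knoevenagel condensation of F1 with 10 at room temperature should give the arylmethylidene triketone F2. This is reduced in the same flask by Hantzsch ester (three-component reductive alkylation of a cyclic 1,3-dione), and the route is rejoined at 21.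

Step 7. C–C bond formation next to the bulky silyl ether may be slow. A second chromenylation at the remaining ring CH and partial loss of the silyl group in the hot amine/acetate medium may compete.
Fallback: set out from 13 and change from the aldol/oxa-6π logic to O-alkylation followed by sigmatropic rearrangement. Copper-catalysed O-propargylation (2-methylbut-3-yn-2-yl trifluoroacetate, CuCl2 cat., DBU, MeCN, 0 °C) should give 1-[2-hydroxy-6-(2-methylbut-3-yn-2-yloxy)-4-(triisopropylsilyloxy)phenyl]-2-methylpropan-1-one F3. Heating F3 in xylene should trigger aromatic Claisen rearrangement to the only free ortho carbon, then a [1,5]-H shift and oxa-6π closure, and the route is rejoined at 16.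

Further compounds
F0 | step 2 | none | none
F1 | step 10 | 5,7-dihydroxy-2,2-dimethyl-8-(2-methylpropanoyl)-2H-chromene-6-carbaldehyde | CC(C)C(=O)c1c(O)c(C=O)c(O)c2C=CC(C)(C)Oc12
F2 | step 10 | arylmethylidene triketone, Knoevenagel adduct of F1 and 10 (not isolated, alkene geometry not fixed) | CC(C)C(=O)C1=C(O)C(=Cc2c(O)c3c(c(C(=O)C(C)C)c2O)OC(C)(C)C=C3)C(=O)C(C)(C)C1=O
F3 | step 7 | 1-[2-hydroxy-6-(2-methylbut-3-yn-2-yloxy)-4-(triisopropylsilyloxy)phenyl]-2-methylpropan-1-one | CC(C)C(=O)c1c(O)cc(O[Si](C(C)C)(C(C)C)C(C)C)cc1OC(C)(C)C#C
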